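**Retrosynthetic overview**
- The target comes from a 2‑methoxy‑3,6‑diaryl‑1,4‑benzoquinone by OMe → OH → OAc exchange, then release of the two phenols (carried as tert‑butyl ethers).
- The quinone ring is not taken from a halogenated arene or quinone (no Suzuki coupling). It is built de novo by a Moore‑type ring expansion (4π opening, then 6π closure) of a 4‑(1‑arylvinyl)‑4‑hydroxycyclobutenone.
- That cyclobutenone comes from 1,2‑addition of a Shapiro‑derived 1‑arylvinyllithium to 3‑aryl‑4‑methoxycyclobutenedione, itself made from dimethyl squarate and an aryllithium.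
- Ring order: the aryl rings and the cyclobutene ring are bought; the six‑membered quinone ring is the only ring formed (step 4).

Assumption: the target has no stereogenic element, so "single enantiomer" is met by the achiral compound itself; the one stereocentre in the route (C4 of 10, racemic) is erased in step 4.

**Step 1**
Reactants: 1 1‑bromo‑4‑tert‑butoxybenzene; 2 dimethyl squarate (3,4‑dimethoxycyclobut‑3‑ene‑1,2‑dione)
Product: 5 3‑(4‑tert‑butoxyphenyl)‑4‑methoxycyclobut‑3‑ene‑1,2‑dione, via aryllithium 3 (not isolated), via lithium alkoxide 4 (not isolated)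
Conditions: 1, n‑BuLi (1.0 eq), THF, −78 °C; cannulate into 2 (1.1 eq), THF, −78 °C, 1 h; TFAA (1.5 eq), −78 °C, 15 min; sat. aq NH4Cl
Reagents that add atoms: water, O
Why: Br/Li exchange and 1,2‑addition of the aryllithium to one squarate carbonyl, then O‑trifluoroacetylation, ionisation to a methoxy‑stabilised allyl/oxocarbenium cation and hydrolysis on quench (squarate addition–TFAA rearrangement) give the aryl cyclobutenedione with no stereocentre left.

**Step 2**
Reactants: 6 1‑(4‑tert‑butoxyphenyl)ethan‑1‑one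
Product: 7 N'‑[(1E)‑1‑(4‑tert‑butoxyphenyl)ethylidene]‑2,4,6‑tri(propan‑2‑yl)benzenesulfonohydrazide
Conditions: TrisNHNH2 (1.05 eq), cat. conc. HCl (1 mol %), MeCN, rt
Reagents that add atoms: 2,4,6‑triisopropylbenzenesulfonohydrazide, CC(C)c1cc(C(C)C)c(S(=O)(=O)NN)c(C(C)C)c1
Why: Acid‑catalysed condensation (arenesulfonylhydrazone formation) gives the E hydrazone for steric reasons, with the N–sulfonyl group syn to the methyl group as the Shapiro reaction needs.

**Step 3**
Reactants: 7 N'‑[(1E)‑1‑(4‑tert‑butoxyphenyl)ethylidene]‑2,4,6‑tri(propan‑2‑yl)benzenesulfonohydrazide; 5 3‑(4‑tert‑butoxyphenyl)‑4‑methoxycyclobut‑3‑ene‑1,2‑dione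
Product: 10 2‑(4‑tert‑butoxyphenyl)‑4‑[1‑(4‑tert‑butoxyphenyl)ethenyl]‑4‑hydroxy‑3‑methoxycyclobut‑2‑en‑1‑one (racemic), via vinyllithium 8 (not isolated), via lithium alkoxide 9 (not isolated)
Conditions: 7 (1.3 eq), n‑BuLi (2.6 eq), THF, −78 → 0 °C (N2 evolution); recool to −78 °C, add 5 (1.0 eq) in THF; sat. aq NH4Cl at −78 °C
Reagents that add atoms: none
Why: The Shapiro reaction (double deprotonation, loss of sulfinate and N2) gives the 1‑arylvinyllithium, which adds 1,2 to the ketone‑like carbonyl next to C–OMe and not to the deactivated vinylogous‑ester carbonyl next to C–Ar (the established regiochemistry of 3‑alkoxycyclobutenediones), and the new carbinol centre is racemic and destroyed in step 4.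

**Step 4**
Reactants: 10 2‑(4‑tert‑butoxyphenyl)‑4‑[1‑(4‑tert‑butoxyphenyl)ethenyl]‑4‑hydroxy‑3‑methoxycyclobut‑2‑en‑1‑one
Product: 13 3,6‑bis(4‑tert‑butoxyphenyl)‑2‑methoxycyclohexa‑2,5‑diene‑1,4‑dione, via dienylketene 11 (not isolated), via hydroquinone 12 (not isolated)
Conditions: PhMe (0.02 M), 110 °C, Ar, 2 h; cool; Ag2O (2 eq), MgSO4, rt
Reagents that add atoms: none
Why: Moore‑type ring expansion, in which thermal conrotatory 4π ring opening with the OH rotating outward gives the (Z)‑dienylketene, 6π electrocyclisation onto the unsubstituted CH2 terminus and tautomerisation give the hydroquinone, and Ag2O oxidises it to the quinone, so the connectivity alone fixes the para‑diaryl pattern with OMe para to H.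

**Step 5**
Reactants: 13 3,6‑bis(4‑tert‑butoxyphenyl)‑2‑methoxycyclohexa‑2,5‑diene‑1,4‑dione
Product: 14 3,6‑bis(4‑tert‑butoxyphenyl)‑2‑hydroxycyclohexa‑2,5‑diene‑1,4‑dione
Conditions: 1 M aq NaOH (3 eq), THF, 0 °C → rt, Ar; then 1 M HCl to pH 3, 0 °C
Reagents that add atoms: sodium hydroxide, [Na+].[OH-]
Why: Addition–elimination of hydroxide at the vinylogous‑ester carbon (vinylogous saponification of a 2‑methoxyquinone) gives the stabilised quinonolate, and the aryl tert‑butyl ethers are inert to base and to the brief cold acidification.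

**Step 6**
Reactants: 14 3,6‑bis(4‑tert‑butoxyphenyl)‑2‑hydroxycyclohexa‑2,5‑diene‑1,4‑dione
Product: 15 2,5‑bis(4‑tert‑butoxyphenyl)‑3,6‑dioxocyclohexa‑1,4‑dien‑1‑yl acetate
Conditions: Ac2O (2 eq), pyridine (3 eq), CH2Cl2, 0 °C → rt
Reagents that add atoms: acetic anhydride, CC(=O)OC(C)=O
Why: O‑acylation of the vinylogous acid (hydroxyquinone) gives the p‑quinone enol acetate, and no other nucleophilic OH is free because both phenols are still tert‑butyl ethers.

**Step 7**
Reactants: 15 2,5‑bis(4‑tert‑butoxyphenyl)‑3,6‑dioxocyclohexa‑1,4‑dien‑1‑yl acetate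
Product: 16 neonambiquinone A, 2,5‑bis(4‑hydroxyphenyl)‑3,6‑dioxocyclohexa‑1,4‑dien‑1‑yl acetate
Conditions: TFA/CH2Cl2 (1:4), 0 °C → rt, 1 h; evaporate cold, no aqueous base
Reagents that add atoms: none
Why: Anhydrous acidolysis (E1 loss of isobutene) of the two aryl tert‑butyl ethers spares the acetoxyquinone, which is acid‑stable and sensitive only to bases and nucleophiles.

**Compound list**
1 | 1‑bromo‑4‑tert‑butoxybenzene | CC(C)(C)Oc1ccc(Br)cc1 | starting material
2 | dimethyl squarate (3,4‑dimethoxycyclobut‑3‑ene‑1,2‑dione) | COC1=C(OC)C(=O)C1=O | starting material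
3 | (4‑tert‑butoxyphenyl)lithium | [Li]c1ccc(OC(C)(C)C)cc1 | intermediate
4 | lithium 1‑(4‑tert‑butoxyphenyl)‑2,3‑dimethoxy‑4‑oxocyclobut‑2‑en‑1‑olate (racemic) | [Li]OC1(c2ccc(OC(C)(C)C)cc2)C(OC)=C(OC)C1=O | intermediate
5 | 3‑(4‑tert‑butoxyphenyl)‑4‑methoxycyclobut‑3‑ene‑1,2‑dione | COC1=C(c2ccc(OC(C)(C)C)cc2)C(=O)C1=O | intermediate
6 | 1‑(4‑tert‑butoxyphenyl)ethan‑1‑one | CC(=O)c1ccc(OC(C)(C)C)cc1 | starting material
7 | N'‑[(1E)‑1‑(4‑tert‑butoxyphenyl)ethylidene]‑2,4,6‑tri(propan‑2‑yl)benzenesulfonohydrazide | C/C(c1ccc(OC(C)(C)C)cc1)=N\NS(=O)(=O)c1c(C(C)C)cc(C(C)C)cc1C(C)C | intermediate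
8 | [1‑(4‑tert‑butoxyphenyl)ethenyl]lithium | [Li]C(=C)c1ccc(OC(C)(C)C)cc1 | intermediate
9 | lithium 3‑(4‑tert‑butoxyphenyl)‑1‑[1‑(4‑tert‑butoxyphenyl)ethenyl]‑2‑methoxy‑4‑oxocyclobut‑2‑en‑1‑olate (racemic) | [Li]OC1(C(=C)c2ccc(OC(C)(C)C)cc2)C(OC)=C(c2ccc(OC(C)(C)C)cc2)C1=O | intermediate
10 | 2‑(4‑tert‑butoxyphenyl)‑4‑[1‑(4‑tert‑butoxyphenyl)ethenyl]‑4‑hydroxy‑3‑methoxycyclobut‑2‑en‑1‑one (racemic) | COC1=C(c2ccc(OC(C)(C)C)cc2)C(=O)C1(O)C(=C)c1ccc(OC(C)(C)C)cc1 | intermediate
11 | (3Z)‑2,5‑bis(4‑tert‑butoxyphenyl)‑4‑hydroxy‑3‑methoxyhexa‑1,3,5‑trien‑1‑one | O=C=C(c1ccc(OC(C)(C)C)cc1)/C(OC)=C(/O)C(=C)c1ccc(OC(C)(C)C)cc1 | intermediate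
12 | 2,5‑bis(4‑tert‑butoxyphenyl)‑3‑methoxybenzene‑1,4‑diol | COc1c(O)c(-c2ccc(OC(C)(C)C)cc2)cc(O)c1-c1ccc(OC(C)(C)C)cc1 | intermediate
13 | 3,6‑bis(4‑tert‑butoxyphenyl)‑2‑methoxycyclohexa‑2,5‑diene‑1,4‑dione | COC1=C(c2ccc(OC(C)(C)C)cc2)C(=O)C=C(c2ccc(OC(C)(C)C)cc2)C1=O | intermediate
14 | 3,6‑bis(4‑tert‑butoxyphenyl)‑2‑hydroxycyclohexa‑2,5‑diene‑1,4‑dione | OC1=C(c2ccc(OC(C)(C)C)cc2)C(=O)C=C(c2ccc(OC(C)(C)C)cc2)C1=O | intermediate
15 | 2,5‑bis(4‑tert‑butoxyphenyl)‑3,6‑dioxocyclohexa‑1,4‑dien‑1‑yl acetate | CC(=O)OC1=C(c2ccc(OC(C)(C)C)cc2)C(=O)C=C(c2ccc(OC(C)(C)C)cc2)C1=O | intermediate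
16 | neonambiquinone A, 2,5‑bis(4‑hydroxyphenyl)‑3,6‑dioxocyclohexa‑1,4‑dien‑1‑yl acetate (achiral) | CC(=O)OC1=C(c2ccc(O)cc2)C(=O)C=C(c2ccc(O)cc2)C1=O | target

**Totals**
Total step count: 7. Longest linear sequence: 6 steps (steps 1, 3, 4, 5, 6, 7; the branch through step 2 is equally long).

**Steps most likely to fail, with fallbacks**

Step 3 (Shapiro generation of the hindered vinyllithium and its clean 1,2‑addition in the presence of lithium sulfinate). The fallback sets out from ketone 6 and comes back at vinyllithium 8. Ketone 6 is condensed with hydrazine hydrate in EtOH to (1E)‑[1‑(4‑tert‑butoxyphenyl)ethylidene]hydrazine F1. This is oxidised with I2 and tetramethylguanidine in Et2O (Barton vinyl iodide synthesis) to 1‑tert‑butoxy‑4‑(1‑iodoethenyl)benzene F2. Iodine–lithium exchange with t‑BuLi (2 eq, Et2O, −78 °C) then gives 8 cold and free of sulfinate, and 8 is added to 5 as in the main route to reach 10.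

Step 5 (aqueous hydroxide on a quinone that still has one free ring CH, where conjugate addition and redox side reactions can compete). The fallback sets out from 13 and comes back at 15, so it also replaces step 6. Instead of attacking the ring carbon, the O–CH3 bond is cleaved by SN2 attack of chloride on the methyl group (LiCl, dry DMF, 90 °C, as for dealkylation of methyl esters and vinylogous esters). This gives lithium 2,5‑bis(4‑tert‑butoxyphenyl)‑3,6‑dioxocyclohexa‑1,4‑dien‑1‑olate F3 without water or hydroxide. F3 is acetylated in the same flask with Ac2O at 0 °C to give 15.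

Step 7 (acid deprotection next to the labile vinylogous anhydride, with possible tert‑butylation of the phenol rings or acetyl loss). The fallback sets out from 14 and comes back at 16 by reversing the order of deprotection and acetylation. Treating 14 with TFA/CH2Cl2 gives 2‑hydroxy‑3,6‑bis(4‑hydroxyphenyl)cyclohexa‑2,5‑diene‑1,4‑dione F4. Its quinone OH (pKa about 4–5) is ionised selectively over the phenols (pKa about 10) with exactly 1.0 eq Et3N. The resulting quinonolate alone is acetylated with 1.0 eq AcCl in THF at −78 °C to give 16 directly.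

**Further compounds**
F1 | step 3 | (1E)‑[1‑(4‑tert‑butoxyphenyl)ethylidene]hydrazine | C/C(c1ccc(OC(C)(C)C)cc1)=N\N
F2 | step 3 | 1‑tert‑butoxy‑4‑(1‑iodoethenyl)benzene | C=C(I)c1ccc(OC(C)(C)C)cc1
F3 | step 5 | lithium 2,5‑bis(4‑tert‑butoxyphenyl)‑3,6‑dioxocyclohexa‑1,4‑dien‑1‑olate | [Li]OC1=C(c2ccc(OC(C)(C)C)cc2)C(=O)C=C(c2ccc(OC(C)(C)C)cc2)C1=O
F4 | step 7 | 2‑hydroxy‑3,6‑bis(4‑hydroxyphenyl)cyclohexa‑2,5‑diene‑1,4‑dione | OC1=C(c2ccc(O)cc2)C(=O)C=C(c2ccc(O)cc2)C1=O
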